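Carbon numbers are the labdane numbers of the target (ring A = C1–C5, C10; ring B = C5–C10).

**Plan**
1. Cuts: ring A at C1–C2 and C3–C4 (a two-carbon ene-dione is removed), then C9–C11 (side chain), then C10–C1 and C10–C20 (two α′-alkylations of a carvone).
2. Forward: ring B is (S)-carvone; C10 is made quaternary (CH3, then CH2OH); the C11–C15 chain from (S)-citronellol is joined by 1,2-addition and oxidative transposition; ring A is closed in one operation; the two acetyls are turned into oxygens; ring B is finished last.
3. Enabling feature: C4 (gem-dimethyl, next to ring-fusion C5–H) is the Markovnikov radical of the carvone isopropenyl group, and C1 is a CH2 on quaternary C10, that is, a neopentyl aldehyde. This 1,4 radical/electrophile pair on the C5–C10 edge of ring B takes up C2–C3 of hex-3-ene-2,5-dione, whose acetyls are latent C2 and C3 oxygens.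
4. Stereochemistry: C5 from (S)-carvone; C10 by alkylation anti to isopropenyl; C13 from (S)-citronellol; C2 by equilibration to equatorial; C3 by hydride delivery to a 3-ketone on which both C3 epimers converge; C9 by suprafacial hydrogen transfer from an allylic diazene at C7.

Key step: step 9

Assumption: centres that arise as mixtures and are later erased or reset (the carbinol carbon of 13; C1–C3 of 16–20) are left undefined in the SMILES, and 21–25 are drawn as the expected major epimer with the C3 substituent equatorial; the minor C3 epimer converges at ketone 26.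

**Route**

Step 1
Reactants: 1 (S)-citronellol
Product: 2 tert-butyl{[(3S)-3,7-dimethyloct-6-en-1-yl]oxy}dimethylsilane
Conditions: TBSCl, imidazole, CH2Cl2, 25 °C
Reagents that add atoms: tert-butyldimethylsilyl chloride, CC(C)(C)[Si](C)(C)Cl
Why: Routine silyl ether formation at the primary hydroxyl, which carries C15 through the organolithium stage and leaves C13 untouched.

Step 2
Reactants: 2 silyl ether
Product: 3 (4S)-6-[(tert-butyldimethylsilyl)oxy]-4-methylhexanoic acid
Conditions: RuCl3·xH2O (cat.), NaIO4, CCl4/MeCN/H2O, 25 °C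
Reagents that add atoms: sodium periodate, [Na+].[O-]I(=O)(=O)=O; water, O
Why: RuO4-catalysed oxidative cleavage of the trisubstituted alkene should give the acid and acetone without touching the remote C13 centre.

Step 3
Reactants: 3 acid
Product: 4 tert-butyl{[(3R)-5-iodo-3-methylpentyl]oxy}dimethylsilane
Conditions: PhI(OAc)2, I2, cyclohexane, hν, reflux
Reagents that add atoms: iodine, II
Why: Radical iododecarboxylation (Hunsdiecker-type reaction) removes one carbon and should give the primary iodide that maps onto C11–C15 (the descriptor changes only by priority).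

Step 4
Reactants: 5 2,5-dimethylfuran
Product: 6 (Z)-hex-3-ene-2,5-dione
Conditions: mCPBA, CH2Cl2, 0 → 25 °C
Reagents that add atoms: 3-chloroperoxybenzoic acid, OOC(=O)c1cccc(Cl)c1
Why: Peracid oxidation of the furan (oxidative ring opening) should give the cis-ene-dione, a doubly activated and symmetrical radical acceptor.

Step 5
Reactants: 7 (S)-carvone
Product: 9 (5S,6R)-2,6-dimethyl-5-(prop-1-en-2-yl)cyclohex-2-en-1-one, via lithium dienolate 8 (not isolated)
Conditions: LiN(i-Pr)2, THF, −78 °C; MeI, −78 → 0 °C
Reagents that add atoms: iodomethane, CI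
Why: Kinetic α′-enolate alkylation should place the future C20 methyl on C10, mainly trans to isopropenyl; this centre is planarised again in step 6, so its configuration is immaterial.

Step 6
Reactants: 9 6-methylcarvone
Product: 11 (5R,6S)-6-(hydroxymethyl)-2,6-dimethyl-5-(prop-1-en-2-yl)cyclohex-2-en-1-one, via lithium enolate 10 (not isolated)
Conditions: LiN(i-Pr)2, THF, −78 °C; CH2O (gas, from cracked paraformaldehyde), −78 °C; AcOH
Reagents that add atoms: formaldehyde, C=O
Why: Aldol addition of the tetrasubstituted enolate to formaldehyde should occur anti to the adjacent C5 isopropenyl group, which sets quaternary C10 with CH3 cis and CH2OH (C1) trans to isopropenyl.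

Step 7
Reactants: 4 iodide; 11 hydroxymethyl ketone
Product: 13 (5R,6S)-1-{(3S)-5-[(tert-butyldimethylsilyl)oxy]-3-methylpentyl}-6-(hydroxymethyl)-2,6-dimethyl-5-(prop-1-en-2-yl)cyclohex-2-en-1-ol (carbinol epimers), via alkyllithium 12 (not isolated)
Conditions: 4 (2.3 equiv), t-BuLi (4.6 equiv), Et2O, −78 °C; then 11, THF, −78 °C; AcOH, H2O
Reagents that add atoms: none
Why: Iodine–lithium exchange and 1,2-addition of the primary alkyllithium to the enone carbonyl, which has no α-hydrogen (as with 2,6,6-trimethylcyclohexenone), should form C9–C11, one equivalent being consumed by the hydroxyl; the carbinol configuration is erased in step 8.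

Step 8
Reactants: 13 diol
Product: 14 2-{(3S)-5-[(tert-butyldimethylsilyl)oxy]-3-methylpentyl}-1,3-dimethyl-4-oxo-6-(prop-1-en-2-yl)cyclohex-2-ene-1-carbaldehyde (CHO trans to isopropenyl)
Conditions: pyridinium chlorochromate C5H5NH[CrO3Cl] (4 equiv), NaOAc, 4 Å MS, CH2Cl2, 25 °C
Reagents that add atoms: none
Why: A [3,3] shift of the tertiary allylic chromate ester transposes oxygen to C7 and gives the C8=C9 enone (Babler–Dauben oxidative transposition), while the same reagent oxidises the primary alcohol to the C1 aldehyde.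

Step 9
Reactants: 14 keto aldehyde; 6 ene-dione
Product: 17 2,3-diacetyl-15-[(tert-butyldimethylsilyl)oxy]-1-hydroxylabd-8-en-7-one (diastereomer mixture at C1–C3), via tertiary C4 radical 15 (not isolated), via iron enolate 16 (not isolated)
Conditions: 6 (3 equiv), Fe(acac)3 (0.5 equiv), PhSiH3 (2.5 equiv), EtOH/(CH2OH)2, 0 → 25 °C
Reagents that add atoms: none
Why: Hydrogen-atom transfer from an iron hydride to the isopropenyl group should give the tertiary C4 radical 15, which adds to the alkene of 6 (C3–C4 bond); single-electron reduction of the adduct radical by divalent iron gives enolate 16, which closes onto the C1 aldehyde (C1–C2 bond). The closest known reaction type is the hydrogen-atom-transfer-initiated radical conjugate addition/aldol annulation (reductive radical–polar crossover) of alkene-tethered aldehydes with unsaturated carbonyl compounds. Ring A closes in the aldol event in the 6-(enolexo)-exo-trig mode after the intermolecular Giese addition, and its trans fusion to ring B follows from the fixed trans arrangement of the C5 and C10 appendages. C4 is not stereogenic; C1, C2 and C3 arise as mixtures without consequence, because C1 is removed in step 10, C2 is equilibrated in step 11 and C3 is reset in steps 15 and 16. The step needs hydrogen-atom transfer to the 1,1-disubstituted alkene only (the tetrasubstituted enone is inert), Markovnikov radical formation, and addition faster than radical reduction, which the excess of the highly electrophilic, symmetrical ene-dione secures without any regiochemical question; the aldehyde should outcompete the hindered conjugated C7 ketone as aldol acceptor.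

Step 10
Reactants: 17 aldol adduct
Product: 19 2,3-diacetyl-15-[(tert-butyldimethylsilyl)oxy]labda-1,8-dien-7-one, via C1 mesylate 18 (not isolated)
Conditions: MsCl, Et3N, CH2Cl2, 0 → 25 °C
Reagents that add atoms: none
Why: Sulfonylation of the aldol hydroxyl and E1cB elimination across C1–C2 (aldol dehydration) remove the C1 oxygen and its stereocentre.

Step 11
Reactants: 19 dienone
Product: 21 2,3-diacetyl-15-[(tert-butyldimethylsilyl)oxy]labd-8-en-7-one (both acetyls equatorial), via kinetic dihydro mixture 20 (not isolated)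
Conditions: H2 (1 atm), Pd/C, EtOAc, 25 °C; filter; DBU (cat.), CH2Cl2, 25 °C
Reagents that add atoms: none
Why: Heterogeneous hydrogenation should saturate the trisubstituted C1=C2 enone but not the tetrasubstituted ring-B enone, and base-mediated enolisation then moves the C2 acetyl to the equatorial position, away from the syn-axial C10 and C4 methyls (thermodynamic control); C3 has only a modest equatorial preference and is corrected in steps 15 and 16.

Step 12
Reactants: 21 diketone
Product: 23 2,3-diacetoxy-15-[(tert-butyldimethylsilyl)oxy]labd-8-en-7-one, via C2 monoacetate 22 (not isolated)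
Conditions: mCPBA (excess), NaHCO3, CHCl3, 25 → 45 °C
Reagents that add atoms: 3-chloroperoxybenzoic acid, OOC(=O)c1cccc(Cl)c1
Why: Twofold Baeyer–Villiger oxidation, with migration of the secondary ring carbons in preference to methyl and with retention (as in the conversion of 20-oxo steroids into 17-acetates), turns both acetyls into acetates; the electron-poor tetrasubstituted enone should resist epoxidation.

Step 13
Reactants: 23 diacetate
Product: 24 2,3,15-trihydroxylabd-8-en-7-one
Conditions: HCl (1.25 M in MeOH), 40 °C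
Reagents that add atoms: none
Why: Acid-catalysed transesterification of both acetates and solvolysis of the primary silyl ether are done at the enone stage, before the acid-sensitive C7=C8 alkene exists.

Step 14
Reactants: 24 triol
Product: 25 3-hydroxy-7-oxolabd-8-ene-2,15-diyl diacetate
Conditions: Ac2O (2.2 equiv), pyridine, CH2Cl2, 0 °C
Reagents that add atoms: acetic anhydride, CC(=O)OC(C)=O
Why: Kinetically selective esterification, since the primary C15 and the unhindered equatorial C2 hydroxyls should acylate far faster than the neopentylic C3 hydroxyl next to the C4 gem-dimethyl group.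

Step 15
Reactants: 25 hydroxy diacetate
Product: 26 3,7-dioxolabd-8-ene-2,15-diyl diacetate
Conditions: Dess–Martin periodinane, NaHCO3, CH2Cl2, 25 °C
Reagents that add atoms: none
Why: Dess–Martin oxidation of the remaining C3 hydroxyl makes both C3 epimers converge on one ketone, and the enolisable C2 acetoxy centre stays or becomes equatorial.

Step 16
Reactants: 26 diketone
Product: 27 3,7-dihydroxylabd-8-ene-2,15-diyl diacetate (both hydroxyls cis to the C10 methyl)
Conditions: NaBH4, CeCl3·7H2O, MeOH, −40 → 0 °C
Reagents that add atoms: none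
Why: Luche reduction of both ketones: hydride should attack C3 axially, opposite the axial C4 methyl, to give the equatorial 3-alcohol, and add 1,2 to the enone along the axial trajectory to give the pseudo-equatorial C7 alcohol.

Step 17
Reactants: 27 diol
Product: 30 (2S,3S,5S,9R,10S,13S)-3-hydroxylabd-7-ene-2,15-diyl diacetate, via C7 sulfonylhydrazine 28 (not isolated), via allylic diazene 29 (not isolated)
Conditions: 2-O2NC6H4SO2NHNH2, PPh3, DEAD, THF, −30 → 25 °C
Reagents that add atoms: none
Why: Mitsunobu displacement of the allylic C7 hydroxyl with inversion gives 28, loss of sulfinic acid gives diazene 29, and its suprafacial retro-ene shift (reductive 1,3-transposition) places hydrogen on C9 trans to the C10 methyl and the alkene at C7=C8; the hindered C3 hydroxyl should not react.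

**Compound list**

1 | (S)-citronellol, (3S)-3,7-dimethyloct-6-en-1-ol | OCC[C@@H](C)CCC=C(C)C | starting material
2 | tert-butyl{[(3S)-3,7-dimethyloct-6-en-1-yl]oxy}dimethylsilane | CC(C)(C)[Si](C)(C)OCC[C@@H](C)CCC=C(C)C | intermediate
3 | (4S)-6-[(tert-butyldimethylsilyl)oxy]-4-methylhexanoic acid | CC(C)(C)[Si](C)(C)OCC[C@@H](C)CCC(=O)O | intermediate
4 | tert-butyl{[(3R)-5-iodo-3-methylpentyl]oxy}dimethylsilane | CC(C)(C)[Si](C)(C)OCC[C@@H](C)CCI | intermediate
5 | 2,5-dimethylfuran | Cc1ccc(C)o1 | starting material
6 | (Z)-hex-3-ene-2,5-dione | CC(=O)/C=C\C(C)=O | intermediate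
7 | (S)-(+)-carvone | O=C1C(C)=CC[C@H](C(C)=C)C1 | starting material
8 | lithium dienolate of 7 (enolate toward C10) | [Li+].[O-]C1=C[C@@H](C(C)=C)CC=C1C | intermediate
9 | (5S,6R)-2,6-dimethyl-5-(prop-1-en-2-yl)cyclohex-2-en-1-one | O=C1C(C)=CC[C@H](C(C)=C)[C@H]1C | intermediate
10 | lithium enolate of 9 (tetrasubstituted, toward C10) | [Li+].[O-]C1=C(C)[C@@H](C(C)=C)CC=C1C | intermediate
11 | (5R,6S)-6-(hydroxymethyl)-2,6-dimethyl-5-(prop-1-en-2-yl)cyclohex-2-en-1-one | O=C1C(C)=CC[C@H](C(C)=C)[C@@]1(C)CO | intermediate
12 | {(3S)-5-[(tert-butyldimethylsilyl)oxy]-3-methylpentyl}lithium | CC(C)(C)[Si](C)(C)OCC[C@@H](C)CC[Li] | intermediate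
13 | (5R,6S)-1-{(3S)-5-[(tert-butyldimethylsilyl)oxy]-3-methylpentyl}-6-(hydroxymethyl)-2,6-dimethyl-5-(prop-1-en-2-yl)cyclohex-2-en-1-ol, carbinol epimers | CC(C)(C)[Si](C)(C)OCC[C@@H](C)CCC1(O)C(C)=CC[C@H](C(C)=C)[C@@]1(C)CO | intermediate
14 | 2-{(3S)-5-[(tert-butyldimethylsilyl)oxy]-3-methylpentyl}-1,3-dimethyl-4-oxo-6-(prop-1-en-2-yl)cyclohex-2-ene-1-carbaldehyde, CHO trans to isopropenyl | CC(C)(C)[Si](C)(C)OCC[C@@H](C)CCC1=C(C)C(=O)C[C@H](C(C)=C)[C@@]1(C)C=O | intermediate
15 | tertiary C4 radical from 14 | CC(C)(C)[Si](C)(C)OCC[C@@H](C)CCC1=C(C)C(=O)C[C@H]([C](C)C)[C@@]1(C)C=O | intermediate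
16 | enolate of the Giese adduct (iron-bound, drawn as the anion) | CC(C)(C)[Si](C)(C)OCC[C@@H](C)CCC1=C(C)C(=O)C[C@H](C(C)(C)C(C(C)=O)C=C(C)[O-])[C@@]1(C)C=O | intermediate
17 | 2,3-diacetyl-15-[(tert-butyldimethylsilyl)oxy]-1-hydroxylabd-8-en-7-one, trans-decalin as in the target, mixture at C1–C3 | CC(C)(C)[Si](C)(C)OCC[C@@H](C)CCC1=C(C)C(=O)C[C@@H]2C(C)(C)C(C(C)=O)C(C(C)=O)C(O)[C@@]12C | intermediate
18 | C1 methanesulfonate of 17 | CC(C)(C)[Si](C)(C)OCC[C@@H](C)CCC1=C(C)C(=O)C[C@@H]2C(C)(C)C(C(C)=O)C(C(C)=O)C(OS(C)(=O)=O)[C@@]12C | intermediate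
19 | 2,3-diacetyl-15-[(tert-butyldimethylsilyl)oxy]labda-1,8-dien-7-one, C3 epimers | CC(C)(C)[Si](C)(C)OCC[C@@H](C)CCC1=C(C)C(=O)C[C@@H]2C(C)(C)C(C(C)=O)C(C(C)=O)=C[C@@]12C | intermediate
20 | 2,3-diacetyl-15-[(tert-butyldimethylsilyl)oxy]labd-8-en-7-one, kinetic C2/C3 epimer mixture | CC(C)(C)[Si](C)(C)OCC[C@@H](C)CCC1=C(C)C(=O)C[C@@H]2C(C)(C)C(C(C)=O)C(C(C)=O)C[C@@]12C | intermediate
21 | 2,3-diacetyl-15-[(tert-butyldimethylsilyl)oxy]labd-8-en-7-one, both acetyls equatorial (2-acetyl trans, 3-acetyl cis to the C10 methyl) | CC(C)(C)[Si](C)(C)OCC[C@@H](C)CCC1=C(C)C(=O)C[C@@H]2C(C)(C)[C@H](C(C)=O)[C@@H](C(C)=O)C[C@@]12C | intermediate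
22 | 2-acetoxy-3-acetyl-15-[(tert-butyldimethylsilyl)oxy]labd-8-en-7-one | CC(C)(C)[Si](C)(C)OCC[C@@H](C)CCC1=C(C)C(=O)C[C@@H]2C(C)(C)[C@H](C(C)=O)[C@@H](OC(C)=O)C[C@@]12C | intermediate
23 | 2,3-diacetoxy-15-[(tert-butyldimethylsilyl)oxy]labd-8-en-7-one | CC(C)(C)[Si](C)(C)OCC[C@@H](C)CCC1=C(C)C(=O)C[C@@H]2C(C)(C)[C@H](OC(C)=O)[C@@H](OC(C)=O)C[C@@]12C | intermediate
24 | 2,3,15-trihydroxylabd-8-en-7-one | OCC[C@@H](C)CCC1=C(C)C(=O)C[C@@H]2C(C)(C)[C@H](O)[C@@H](O)C[C@@]12C | intermediate
25 | 3-hydroxy-7-oxolabd-8-ene-2,15-diyl diacetate | CC(=O)OCC[C@@H](C)CCC1=C(C)C(=O)C[C@@H]2C(C)(C)[C@H](O)[C@@H](OC(C)=O)C[C@@]12C | intermediate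
26 | 3,7-dioxolabd-8-ene-2,15-diyl diacetate | CC(=O)OCC[C@@H](C)CCC1=C(C)C(=O)C[C@@H]2C(C)(C)C(=O)[C@@H](OC(C)=O)C[C@@]12C | intermediate
27 | 3,7-dihydroxylabd-8-ene-2,15-diyl diacetate, both hydroxyls cis to the C10 methyl | CC(=O)OCC[C@@H](C)CCC1=C(C)[C@H](O)C[C@@H]2C(C)(C)[C@H](O)[C@@H](OC(C)=O)C[C@@]12C | intermediate
28 | C7 N-(2-nitrobenzenesulfonyl)hydrazine from 27, C7 inverted | CC(=O)OCC[C@@H](C)CCC1=C(C)[C@@H](N(N)S(=O)(=O)c3ccccc3[N+](=O)[O-])C[C@@H]2C(C)(C)[C@H](O)[C@@H](OC(C)=O)C[C@@]12C | intermediate
29 | C7 allylic diazene | CC(=O)OCC[C@@H](C)CCC1=C(C)[C@@H](N=N)C[C@@H]2C(C)(C)[C@H](O)[C@@H](OC(C)=O)C[C@@]12C | intermediate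
30 | (2S,3S,5S,9R,10S,13S)-3-hydroxylabd-7-ene-2,15-diyl diacetate, CNP0144124.2 | CC(=O)OCC[C@@H](C)CC[C@@H]1C(C)=CC[C@@H]2C(C)(C)[C@H](O)[C@@H](OC(C)=O)C[C@@]12C | target

**Step count and risks**

Total step count: 17. Longest linear sequence: 14 steps (steps 1–3 and 7–17, from (S)-citronellol). Steps 5–6 (from (S)-carvone) join at step 7, and step 4 (from 2,5-dimethylfuran) joins at step 9.

Steps most likely to fail:

1. Step 9. Hydrogenative quenching of the tertiary radical or reduction of the ene-dione may outrun the conjugate addition, and the enolate may be protonated before it closes the ring. The two bonds would then be made one after the other by chain and condensation chemistry, setting out from 14. Dry HCl (CH2Cl2, −78 °C) should add in the Markovnikov sense to the isopropenyl group to give the tertiary chloride F1. Bu3SnH/AIBN with excess 6 (benzene, 80 °C, slow addition of the stannane) should give the open-chain Giese adduct F2, which contains the C3–C4 bond. Pyrrolidinium acetate (cat., toluene, 60 °C) should then close C1–C2 by intramolecular aldol condensation, which comes back to the route at enone 19.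

2. Step 17. The Mitsunobu displacement at the allylic carbinol beside the tetrasubstituted alkene may be slow, so that elimination to a diene, SN2′ attack or activation of the C3 hydroxyl competes. Setting out from 27, methyl chloroformate/pyridine (CH2Cl2, −20 °C) should acylate only the allylic hydroxyl to give the C7 methyl carbonate F3. Pd(OAc)2/PBu3 with HCO2H/Et3N (THF, 40 °C) should ionise it with zerovalent palladium anti to the leaving group and deliver hydride from the metal to the more substituted allyl terminus C9 (formate hydrogenolysis with allylic transposition). This gives the same C9 configuration and the C7=C8 alkene, and comes back to the route at target 30.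

3. Step 14. Site selectivity may be lost, with acetylation of the C3 hydroxyl or incomplete acetylation at C2. Setting out from 24, Bu2SnO (toluene, reflux, removal of water) should give the 2,3-O-dibutylstannylene acetal F4. AcCl (2.1 equiv) and Et3N (CH2Cl2, 0 °C) should then acylate the tin-activated, less hindered O2 and the primary C15 hydroxyl, which comes back to the route at 25.

**Further compounds**

F1 | step 9 | tertiary chloride from Markovnikov addition of HCl to the isopropenyl group of 14 | CC(C)(C)[Si](C)(C)OCC[C@@H](C)CCC1=C(C)C(=O)C[C@H](C(C)(C)Cl)[C@@]1(C)C=O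
F2 | step 9 | open-chain Giese adduct of the C4 radical with 6 (C3 epimers) | CC(C)(C)[Si](C)(C)OCC[C@@H](C)CCC1=C(C)C(=O)C[C@H](C(C)(C)C(CC(C)=O)C(C)=O)[C@@]1(C)C=O
F3 | step 17 | C7 methyl carbonate of 27 | CC(=O)OCC[C@@H](C)CCC1=C(C)[C@H](OC(=O)OC)C[C@@H]2C(C)(C)[C@H](O)[C@@H](OC(C)=O)C[C@@]12C
F4 | step 14 | 2,3-O-dibutylstannylene acetal of 24 | OCC[C@@H](C)CCC1=C(C)C(=O)C[C@@H]2C(C)(C)[C@@H]3O[Sn](CCCC)(CCCC)O[C@H]3C[C@@]12C
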